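Numbering (cembrane): C1 carries the isopropenyl group C15(=C16H2)C17H3, C2 the secondary acetate, C3=C4 the C18H2OAc branch, C7 the free hydroxyl, C8 the exocyclic methylene C19, C11=C12 the methyl C20. C1–C14 form the only ring, a 14-membered carbocycle.
Cuts, in retrosynthetic order: the acetates and silyl groups, then ring bond C1–C2, then chain bond C7–C8, then chain bond C4–C5.
Enabling feature: O–C2–C1–C15=C16 is a homoallylic alcohol with C1 and C2 in the ring and C15=C16 outside it, the retron of a carbonyl allylation with allyl transposition. An open chain ending in a C2 enal and a C16 allylic bromide (two electrophilic carbons) can therefore be closed by reductive polarity reversal with CrCl2.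
Forward: fragment 1 (C2–C7, C18) comes from 2-butyne-1,4-diol and a zinc homoenolate, fragment 2 (C8–C17, C19, C20) from (E)-geranylacetone. They are joined at C7–C8 by Ni/Cr alkenylation, the chain ends are adjusted, the ring closes at C1–C2, and the acetates go on last.
Stereochemistry: C3=C4 comes from trans-hydroalumination/iodination and a stereoretentive Negishi coupling, C11=C12 from geranylacetone, and C7 from a chiral sulfonamide-oxazoline ligand on chromium. C1/C2 anti comes from the chair transition state of the (E)-allylchromium (E geometry from the SeO2 oxidation), and the absolute sense from a chiral bis(oxazolinyl)carbazole ligand.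

Key step: step 13

Assumption: the sense of induction of the two chiral chromium ligands (step 8 and the intermolecular fallback allylation to F3) is assigned by analogy with simpler aldehydes. If a trial shows the opposite sense, the antipodal ligand from (R)-valinol (step 8) or (S)-valinol (for F3) is used and nothing else in the route changes. In step 13 whichever enantiomer of the valinol-derived carbazole ligand delivers 1R,2S in a trial is taken.

Step 1
Reactants: 1 2-butyne-1,4-diol
Product: 2 4-(tert-butyldiphenylsilyloxy)but-2-yn-1-ol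
Conditions: TBDPSCl (1 equiv), imidazole, DMF, 0 °C to rt, diol in threefold excess
Reagents that add atoms: tert-butyldiphenylsilyl chloride, CC(C)(C)[Si](Cl)(c1ccccc1)c1ccccc1
Why: Statistical monosilylation of an excess of the symmetrical diol (standard O-silylation) leaves one hydroxyl free to direct step 2 and puts the most robust silyl group on the future C18 oxygen.

Step 2
Reactants: 2 4-(tert-butyldiphenylsilyloxy)but-2-yn-1-ol
Product: 4 (Z)-4-(tert-butyldiphenylsilyloxy)-3-iodobut-2-en-1-ol, via cyclic alkenylalanate 3 (not isolated)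
Conditions: NaAlH2(OCH2CH2OMe)2 (1.1 equiv), THF, 0 °C to rt; then I2, −78 °C to 0 °C; aq. potassium sodium tartrate
Reagents that add atoms: iodine, II
Why: Hydroxyl-directed trans-hydroalumination of the propargylic alcohol places aluminium on the distal alkyne carbon inside a five-membered ring, and iodinolysis with retention gives the (Z)-iodide, so that C2 and the future C5 end up cis on C3=C4.

Step 3
Reactants: 4 (Z)-4-(tert-butyldiphenylsilyloxy)-3-iodobut-2-en-1-ol
Product: 5 (Z)-1-(tert-butyldiphenylsilyloxy)-2-iodo-4-(triethylsilyloxy)but-2-ene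
Conditions: TESCl, imidazole, CH2Cl2, 0 °C
Reagents that add atoms: triethylsilyl chloride, CC[Si](Cl)(CC)CC
Why: Standard O-silylation puts the most labile silyl group of the route on the C2 oxygen, which is the first one to be addressed later (step 10).

Step 4
Reactants: 5 (Z)-1-(tert-butyldiphenylsilyloxy)-2-iodo-4-(triethylsilyloxy)but-2-ene; 6 3-ethoxy-3-oxopropylzinc bromide (commercial THF solution)
Product: 7 ethyl (E)-4-[(tert-butyldiphenylsilyloxy)methyl]-6-(triethylsilyloxy)hex-4-enoate
Conditions: Pd(dppf)Cl2 (5 mol %), THF, rt to 45 °C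
Reagents that add atoms: none
Why: Negishi sp2–sp3 cross-coupling of a zinc homoenolate with an alkenyl iodide forms C4–C5 with retention of the alkene geometry, tolerates ester and silyl ethers, and the wide-bite-angle ligand suppresses β-hydride elimination.

Step 5
Reactants: 7 ethyl (E)-4-[(tert-butyldiphenylsilyloxy)methyl]-6-(triethylsilyloxy)hex-4-enoate
Product: 8 (E)-4-[(tert-butyldiphenylsilyloxy)methyl]-6-(triethylsilyloxy)hex-4-enal
Conditions: iBu2AlH (1.05 equiv), CH2Cl2, −78 °C; aq. potassium sodium tartrate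
Reagents that add atoms: none
Why: Low-temperature partial reduction of an ester to the aldehyde with iBu2AlH is standard and leaves the silyl ethers and the trisubstituted alkene untouched.

Step 6
Reactants: 9 (E)-geranylacetone [(5E)-6,10-dimethylundeca-5,9-dien-2-one]
Product: 11 (5E)-6,10-dimethylundeca-1,5,9-trien-2-yl trifluoromethanesulfonate, via lithium enolate 10 (not isolated)
Conditions: LiN(iPr)2 (commercial solution, 1.1 equiv), THF, −78 °C; then PhNTf2, −78 °C to 0 °C
Reagents that add atoms: N-phenylbis(trifluoromethanesulfonimide), O=S(=O)(N(c1ccccc1)S(=O)(=O)C(F)(F)F)C(F)(F)F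
Why: Kinetic deprotonation of the methyl ketone at its CH3 group by the hindered amide and O-triflation of the less substituted enolate (enol triflate synthesis) give the 1,1-disubstituted alkenyl triflate that already holds C8=C19.

Step 7
Reactants: 11 (5E)-6,10-dimethylundeca-1,5,9-trien-2-yl trifluoromethanesulfonate
Product: 12 (5E,9E)-11-hydroxy-6,10-dimethylundeca-1,5,9-trien-2-yl trifluoromethanesulfonate
Conditions: SeO2 (0.2 equiv), tBuOOH (2 equiv), salicylic acid (0.1 equiv), CH2Cl2, 0 °C to rt, stopped at partial conversion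
Reagents that add atoms: tert-butyl hydroperoxide, CC(C)(C)OO (oxygen atom, relayed by SeO2, O=[Se]=O)
Why: Riley-type allylic oxidation (ene reaction followed by [2,3]-sigmatropic shift) attacks the most accessible gem-dimethyl alkene at its (E)-methyl group, which fixes the E geometry of the later allyl unit, while the electron-poor enol triflate alkene should stay inert.

Step 8
Reactants: 8 (E)-4-[(tert-butyldiphenylsilyloxy)methyl]-6-(triethylsilyloxy)hex-4-enal; 12 (5E,9E)-11-hydroxy-6,10-dimethylundeca-1,5,9-trien-2-yl trifluoromethanesulfonate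
Product: 14 (2E,6E,11R,14E)-14-[(tert-butyldiphenylsilyloxy)methyl]-2,6-dimethyl-10-methylidene-16-(triethylsilyloxy)hexadeca-2,6,14-triene-1,11-diol, via alkenylchromium species 13 (not isolated)
Conditions: CrCl2 (3 equiv), N-[2-((4S)-4-isopropyl-4,5-dihydrooxazol-2-yl)-6-methylphenyl]methanesulfonamide (3.3 equiv), Et3N (3.3 equiv), THF, rt; NiCl2 (5 mol %), then 8 and 12, rt; aqueous work-up
Reagents that add atoms: none
Why: In this Nozaki–Hiyama–Kishi alkenylation zerovalent nickel inserts into the carbon–triflate bond, transmetallation gives 13, which adds only to the aldehyde and tolerates the free hydroxyl, and the chiral sulfonamide-oxazoline on chromium directs attack to the Si face of 8, which sets 7R (C11 of this chain name).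

Step 9
Reactants: 14 the diol from step 8
Product: 15 1,11-bis(tert-butyldimethylsilyl) ether of 14
Conditions: TBSOTf (2.5 equiv), 2,6-lutidine, CH2Cl2, −78 °C to 0 °C
Reagents that add atoms: tert-butyldimethylsilyl trifluoromethanesulfonate, CC(C)(C)[Si](C)(C)OS(=O)(=O)C(F)(F)F
Why: Silylation with a silyl triflate and a hindered base covers the primary C16 and the hindered secondary C7 hydroxyl in one operation and does not disturb the TES and TBDPS ethers.

Step 10
Reactants: 15 1,11-bis(tert-butyldimethylsilyl) ether of 14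
Product: 16 (2E,6R,10E,14E)-6,16-bis(tert-butyldimethylsilyloxy)-3-[(tert-butyldiphenylsilyloxy)methyl]-11,15-dimethyl-7-methylidenehexadeca-2,10,14-trienal
Conditions: (COCl)2, DMSO, CH2Cl2, −78 °C to −30 °C; Et3N, to 0 °C
Reagents that add atoms: none
Why: Swern conditions oxidise primary TES ethers directly to aldehydes because the chlorosulfonium salt attacks the least hindered silyl ether oxygen, whereas TBS and TBDPS ethers are inert, so that the C2 enal is unveiled in one step at low temperature without loss of the C3=C4 geometry.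

Step 11
Reactants: 16 the bis-TBS enal from step 10
Product: 17 (2E,6R,10E,14E)-6-(tert-butyldimethylsilyloxy)-3-[(tert-butyldiphenylsilyloxy)methyl]-16-hydroxy-11,15-dimethyl-7-methylidenehexadeca-2,10,14-trienal
Conditions: HF·pyridine, pyridine, THF, 0 °C
Reagents that add atoms: none
Why: Graded silyl lability under buffered fluoride lets the primary allylic TBS ether fall well before the hindered secondary TBS ether and the TBDPS ether (selective desilylation).

Step 12
Reactants: 17 the C16 allylic alcohol from step 11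
Product: 18 (2E,6R,10E,14E)-16-bromo-6-(tert-butyldimethylsilyloxy)-3-[(tert-butyldiphenylsilyloxy)methyl]-11,15-dimethyl-7-methylidenehexadeca-2,10,14-trienal
Conditions: PPh3, NBS (premixed), CH2Cl2, −20 °C
Reagents that add atoms: N-bromosuccinimide, O=C1CCC(=O)N1Br
Why: Appel-type bromination replaces the primary allylic hydroxyl by SN2 without allylic transposition under neutral conditions that spare the enal, and PPh3/NBS is chosen over PPh3/CBr4 to exclude dibromo-olefination of the aldehyde.

Step 13
Reactants: 18 the bromo enal from step 12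
Product: 20 (1R,2S,3E,7R,11E)-7-(tert-butyldimethylsilyloxy)-18-(tert-butyldiphenylsilyloxy)cembra-3,8(19),11,15-tetraen-2-ol, via allylchromium species 19 (not isolated)
Conditions: CrCl2 (4 equiv), 1,8-bis(4-isopropyl-4,5-dihydrooxazol-2-yl)-3,6-diphenyl-9H-carbazole (4.4 equiv; ligand enantiomer chosen to give 20), iPr2NEt (4.4 equiv), THF, rt, 1 h; 18 added by syringe pump over 10 h (final 2 mM), rt; aqueous work-up, ligand recovered
Reagents that add atoms: none
Why: Two one-electron transfers from the ligated CrCl2 reduce only the allylic carbon–bromine bond of 18 and turn the electrophilic C16–C15–C1 allyl unit into the nucleophilic (E)-allylchromium 19 (trivalent chromium), so that two acceptor carbons, C1 and the aldehyde carbon C2, are joined by polarity reversal; the closest known reaction type is the intramolecular Nozaki–Hiyama–Kishi allylation of ω-formyl allylic halides that closes 12- to 14-membered carbocycles, combined with the ligand-controlled asymmetric version known for 2,3-disubstituted allyl halides. The aldehyde oxygen binds to chromium and the γ-carbon C1 attacks C2 through a six-membered chair (Zimmerman–Traxler) array, which moves the double bond to C15=C16 and so creates the isopropenyl group in the same event. The 14-membered ring closes in a 14-exo-trig mode at the carbonyl group (C=O outside the new ring) and with allyl transposition (SE2′) at the other end, so that C15 and C16 of the 16-atom chain are left outside the ring. The relative configuration at C1/C2 (anti, 1R,2S) follows from the E geometry of 19, with C14 and the alkenyl residue C3 both equatorial in the chair. The absolute sense, attack on the Re face of the enal, is imposed by the twofold-symmetric bis(oxazolinyl)carbazolide on chromium, because the resident C7 stereocentre lies five bonds from C2 and should exert little bias of its own. The step needs ring closure over oligomerisation (slow addition, high dilution), 1,2- over 1,4-addition and γ- over α-attack (both inherent to the closed chromium chair), and inertness of the silyl ethers and of the C3=C4 geometry (neutral medium, room temperature, no nickel salt).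

Step 14
Reactants: 20 the macrocyclic C2 alcohol from step 13
Product: 21 (1R,2S,3E,7R,11E)-2-acetoxy-7-(tert-butyldimethylsilyloxy)-18-(tert-butyldiphenylsilyloxy)cembra-3,8(19),11,15-tetraene
Conditions: Ac2O, pyridine, DMAP (cat.), CH2Cl2, rt
Reagents that add atoms: acetic anhydride, CC(=O)OC(C)=O
Why: DMAP-catalysed acylation esterifies the only free hydroxyl with retention at C2.

Step 15
Reactants: 21 the C2 acetate from step 14
Product: 22 (1R,2S,3E,7R,11E)-2-acetoxycembra-3,8(19),11,15-tetraene-7,18-diol
Conditions: Bu4NF, AcOH (1:1), THF, rt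
Reagents that add atoms: none
Why: Fluoride desilylation buffered with AcOH removes the TBDPS and the secondary TBS group together without cleaving the acetate, which cannot migrate to the C18 hydroxyl because C2 and C18 are trans on C3=C4.

Step 16
Reactants: 22 the 7,18-diol from step 15
Product: 23 (1R,2S,3E,7R,11E)-2,18-diacetoxycembra-3,8(19),11,15-tetraen-7-ol (target)
Conditions: AcCl (1.1 equiv), 2,4,6-collidine, CH2Cl2, −78 °C
Reagents that add atoms: acetyl chloride, CC(=O)Cl
Why: Chemoselective acylation with AcCl and a hindered pyridine base at low temperature acetylates the unhindered primary allylic C18 hydroxyl much faster than the secondary C7 hydroxyl next to the C8 methylene.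

Compound list
1 | 2-butyne-1,4-diol | OCC#CCO | starting material
2 | 4-(tert-butyldiphenylsilyloxy)but-2-yn-1-ol | OCC#CCO[Si](c1ccccc1)(c1ccccc1)C(C)(C)C | intermediate
3 | cyclic alkenylalanate, sodium salt (not isolated) | [Na+].COCCO[Al-]1(OCCOC)OCC=C1CO[Si](c1ccccc1)(c1ccccc1)C(C)(C)C | intermediate
4 | (Z)-4-(tert-butyldiphenylsilyloxy)-3-iodobut-2-en-1-ol | OC/C=C(\I)CO[Si](c1ccccc1)(c1ccccc1)C(C)(C)C | intermediate
5 | (Z)-1-(tert-butyldiphenylsilyloxy)-2-iodo-4-(triethylsilyloxy)but-2-ene | CC[Si](CC)(CC)OC/C=C(\I)CO[Si](c1ccccc1)(c1ccccc1)C(C)(C)C | intermediate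
6 | 3-ethoxy-3-oxopropylzinc bromide | CCOC(=O)CC[Zn]Br | starting material
7 | ethyl (E)-4-[(tert-butyldiphenylsilyloxy)methyl]-6-(triethylsilyloxy)hex-4-enoate | CCOC(=O)CC/C(=C\CO[Si](CC)(CC)CC)CO[Si](c1ccccc1)(c1ccccc1)C(C)(C)C | intermediate
8 | (E)-4-[(tert-butyldiphenylsilyloxy)methyl]-6-(triethylsilyloxy)hex-4-enal | O=CCC/C(=C\CO[Si](CC)(CC)CC)CO[Si](c1ccccc1)(c1ccccc1)C(C)(C)C | intermediate
9 | (E)-geranylacetone | CC(=O)CC/C=C(\C)CCC=C(C)C | starting material
10 | lithium enolate of 9, less substituted (not isolated) | [Li]OC(=C)CC/C=C(\C)CCC=C(C)C | intermediate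
11 | (5E)-6,10-dimethylundeca-1,5,9-trien-2-yl trifluoromethanesulfonate | C=C(OS(=O)(=O)C(F)(F)F)CC/C=C(\C)CCC=C(C)C | intermediate
12 | (5E,9E)-11-hydroxy-6,10-dimethylundeca-1,5,9-trien-2-yl trifluoromethanesulfonate | C=C(OS(=O)(=O)C(F)(F)F)CC/C=C(\C)CC/C=C(\C)CO | intermediate
13 | alkenylchromium species from 12, drawn as the dichloride with the chiral ligand omitted (not isolated) | C=C([Cr](Cl)Cl)CC/C=C(\C)CC/C=C(\C)CO | intermediate
14 | (2E,6E,11R,14E)-14-[(tert-butyldiphenylsilyloxy)methyl]-2,6-dimethyl-10-methylidene-16-(triethylsilyloxy)hexadeca-2,6,14-triene-1,11-diol | C=C(CC/C=C(\C)CC/C=C(\C)CO)[C@@H](CC/C(=C\CO[Si](CC)(CC)CC)CO[Si](c1ccccc1)(c1ccccc1)C(C)(C)C)O | intermediate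
15 | 1,11-bis(tert-butyldimethylsilyl) ether of 14 | C=C(CC/C=C(\C)CC/C=C(\C)CO[Si](C)(C)C(C)(C)C)[C@@H](CC/C(=C\CO[Si](CC)(CC)CC)CO[Si](c1ccccc1)(c1ccccc1)C(C)(C)C)O[Si](C)(C)C(C)(C)C | intermediate
16 | (2E,6R,10E,14E)-6,16-bis(tert-butyldimethylsilyloxy)-3-[(tert-butyldiphenylsilyloxy)methyl]-11,15-dimethyl-7-methylidenehexadeca-2,10,14-trienal | C=C(CC/C=C(\C)CC/C=C(\C)CO[Si](C)(C)C(C)(C)C)[C@@H](CC/C(=C\C=O)CO[Si](c1ccccc1)(c1ccccc1)C(C)(C)C)O[Si](C)(C)C(C)(C)C | intermediate
17 | (2E,6R,10E,14E)-6-(tert-butyldimethylsilyloxy)-3-[(tert-butyldiphenylsilyloxy)methyl]-16-hydroxy-11,15-dimethyl-7-methylidenehexadeca-2,10,14-trienal | C=C(CC/C=C(\C)CC/C=C(\C)CO)[C@@H](CC/C(=C\C=O)CO[Si](c1ccccc1)(c1ccccc1)C(C)(C)C)O[Si](C)(C)C(C)(C)C | intermediate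
18 | (2E,6R,10E,14E)-16-bromo-6-(tert-butyldimethylsilyloxy)-3-[(tert-butyldiphenylsilyloxy)methyl]-11,15-dimethyl-7-methylidenehexadeca-2,10,14-trienal | C=C(CC/C=C(\C)CC/C=C(\C)CBr)[C@@H](CC/C(=C\C=O)CO[Si](c1ccccc1)(c1ccccc1)C(C)(C)C)O[Si](C)(C)C(C)(C)C | intermediate
19 | (E)-allylchromium species from 18, drawn as the dichloride with the chiral ligand omitted (not isolated) | C=C(CC/C=C(\C)CC/C=C(\C)C[Cr](Cl)Cl)[C@@H](CC/C(=C\C=O)CO[Si](c1ccccc1)(c1ccccc1)C(C)(C)C)O[Si](C)(C)C(C)(C)C | intermediate
20 | (1R,2S,3E,7R,11E)-7-(tert-butyldimethylsilyloxy)-18-(tert-butyldiphenylsilyloxy)cembra-3,8(19),11,15-tetraen-2-ol | C=C1CC/C=C(\C)CC[C@H](C(=C)C)[C@@H](O)/C=C(/CO[Si](c2ccccc2)(c2ccccc2)C(C)(C)C)CC[C@H]1O[Si](C)(C)C(C)(C)C | intermediate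
21 | (1R,2S,3E,7R,11E)-2-acetoxy-7-(tert-butyldimethylsilyloxy)-18-(tert-butyldiphenylsilyloxy)cembra-3,8(19),11,15-tetraene | C=C1CC/C=C(\C)CC[C@H](C(=C)C)[C@@H](OC(C)=O)/C=C(/CO[Si](c2ccccc2)(c2ccccc2)C(C)(C)C)CC[C@H]1O[Si](C)(C)C(C)(C)C | intermediate
22 | (1R,2S,3E,7R,11E)-2-acetoxycembra-3,8(19),11,15-tetraene-7,18-diol | C=C1CC/C=C(\C)CC[C@H](C(=C)C)[C@@H](OC(C)=O)/C=C(/CO)CC[C@H]1O | intermediate
23 | (1R,2S,3E,7R,11E)-2,18-diacetoxycembra-3,8(19),11,15-tetraen-7-ol | C=C1CC/C=C(\C)CC[C@H](C(=C)C)[C@@H](OC(C)=O)/C=C(/COC(C)=O)CC[C@H]1O | target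

Total step count: 16. Longest linear sequence: 14 (steps 1–5 and 8–16).

Steps most likely to fail

Step 13. Oligomerisation may compete with ring closure. Facial selectivity at the enal may erode if the conformational demands of the forming 14-membered ring oppose the ligand. The allylchromium may also be lost by protonation during the long addition.
The fallback forms C1–C2 in an open chain and closes the ring at another bond. It sets out from 12 and 7 and comes back at 22.
- PPh3/NBS turns 12 into the bromo triflate F1.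
- Swern oxidation of the TES ether of 7 gives the enal ester F2.
- The intermolecular asymmetric Nozaki–Hiyama–Kishi allylation of F2 with F1 (CrCl2, 1,8-bis[(4R)-4-isopropyl-4,5-dihydrooxazol-2-yl]-3,6-diphenyl-9H-carbazole, iPr2NEt, THF, no nickel salt) gives the anti homoallylic alcohol F3. C1 and C2 are set by the ligand alone, with no other stereocentre present.
- iBu2AlH (2.2 equiv, −78 °C) reduces the ester to the hydroxy aldehyde F4, and Ac2O/pyridine gives the acetoxy aldehyde F5.
- A Ni/Cr alkenyl triflate–aldehyde macrocyclisation at high dilution, with the sulfonamide ligand of step 8, closes C7–C8 and gives the macrocyclic allylic alcohol F6.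
- Bu4NF/AcOH removes the TBDPS group to give 22.

Step 8. Facial selectivity at the unbranched aldehyde may be poor. Activation of the enol triflate may be sluggish, and the alkenyl unit may homocouple.
The fallback sets C7 by reduction instead of by carbon–carbon bond formation. It sets out from 8 and 12 and comes back at 15.
- Coupling without chiral ligand (CrCl2, NiCl2 cat., DMF) gives the C7-epimeric diol F7.
- TBSCl (1.05 equiv)/imidazole silylates only the primary hydroxyl to give the mono-TBS ether F8.
- Dess–Martin periodinane gives the α-methylene ketone F9.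
- Corey–Bakshi–Shibata reduction gives the (7R)-alcohol F10. It uses (S)-2-methyl-CBS-oxazaborolidine and catecholborane in toluene at −78 °C, with the branched alkenyl group acting as the large residue.
- TBSOTf/2,6-lutidine gives 15.

Step 7. Site selectivity between the terminal and the internal trisubstituted alkene may be poor. The alcohol may be over-oxidised to the enal, and the enol triflate may be lost in the acidic peroxide medium.
The fallback oxidises before the triflate exists. It sets out from 9 and comes back at 12.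
- SeO2/tBuOOH on the ketone gives the hydroxy ketone F11.
- TBSCl/imidazole gives the silyl ether F12.
- LiN(iPr)2 then PhNTf2 gives the silylated enol triflate F13.
- HF·pyridine gives 12.

Further compounds
F1 | step 13 | (5E,9E)-11-bromo-6,10-dimethylundeca-1,5,9-trien-2-yl trifluoromethanesulfonate | C=C(OS(=O)(=O)C(F)(F)F)CC/C=C(\C)CC/C=C(\C)CBr
F2 | step 13 | ethyl (E)-4-[(tert-butyldiphenylsilyloxy)methyl]-6-oxohex-4-enoate | CCOC(=O)CC/C(=C\C=O)CO[Si](c1ccccc1)(c1ccccc1)C(C)(C)C
F3 | step 13 | ethyl (4E,6S,7R,10E)-4-[(tert-butyldiphenylsilyloxy)methyl]-6-hydroxy-10-methyl-7-(prop-1-en-2-yl)-14-(trifluoromethylsulfonyloxy)pentadeca-4,10,14-trienoate | C=C(OS(=O)(=O)C(F)(F)F)CC/C=C(\C)CC[C@H](C(=C)C)[C@@H](O)/C=C(/CO[Si](c1ccccc1)(c1ccccc1)C(C)(C)C)CCC(=O)OCC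
F4 | step 13 | hydroxy aldehyde from F3 (CHO in place of CO2Et) | C=C(OS(=O)(=O)C(F)(F)F)CC/C=C(\C)CC[C@H](C(=C)C)[C@@H](O)/C=C(/CO[Si](c1ccccc1)(c1ccccc1)C(C)(C)C)CCC=O
F5 | step 13 | C2 acetate of F4 | C=C(OS(=O)(=O)C(F)(F)F)CC/C=C(\C)CC[C@H](C(=C)C)[C@@H](OC(C)=O)/C=C(/CO[Si](c1ccccc1)(c1ccccc1)C(C)(C)C)CCC=O
F6 | step 13 | (1R,2S,3E,7R,11E)-2-acetoxy-18-(tert-butyldiphenylsilyloxy)cembra-3,8(19),11,15-tetraen-7-ol | C=C1CC/C=C(\C)CC[C@H](C(=C)C)[C@@H](OC(C)=O)/C=C(/CO[Si](c2ccccc2)(c2ccccc2)C(C)(C)C)CC[C@H]1O
F7 | step 8 | diol 14 as the mixture of C7 epimers | C=C(CC/C=C(\C)CC/C=C(\C)CO)C(CC/C(=C\CO[Si](CC)(CC)CC)CO[Si](c1ccccc1)(c1ccccc1)C(C)(C)C)O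
F8 | step 8 | primary (C16) TBS ether of F7 | C=C(CC/C=C(\C)CC/C=C(\C)CO[Si](C)(C)C(C)(C)C)C(CC/C(=C\CO[Si](CC)(CC)CC)CO[Si](c1ccccc1)(c1ccccc1)C(C)(C)C)O
F9 | step 8 | C7 ketone (α-methylene ketone) from F8 | C=C(CC/C=C(\C)CC/C=C(\C)CO[Si](C)(C)C(C)(C)C)C(=O)CC/C(=C\CO[Si](CC)(CC)CC)CO[Si](c1ccccc1)(c1ccccc1)C(C)(C)C
F10 | step 8 | (7R)-alcohol from F9 | C=C(CC/C=C(\C)CC/C=C(\C)CO[Si](C)(C)C(C)(C)C)[C@@H](CC/C(=C\CO[Si](CC)(CC)CC)CO[Si](c1ccccc1)(c1ccccc1)C(C)(C)C)O
F11 | step 7 | (5E,9E)-11-hydroxy-6,10-dimethylundeca-5,9-dien-2-one | CC(=O)CC/C=C(\C)CC/C=C(\C)CO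
F12 | step 7 | (5E,9E)-11-(tert-butyldimethylsilyloxy)-6,10-dimethylundeca-5,9-dien-2-one | CC(=O)CC/C=C(\C)CC/C=C(\C)CO[Si](C)(C)C(C)(C)C
F13 | step 7 | (5E,9E)-11-(tert-butyldimethylsilyloxy)-6,10-dimethylundeca-1,5,9-trien-2-yl trifluoromethanesulfonate | C=C(OS(=O)(=O)C(F)(F)F)CC/C=C(\C)CC/C=C(\C)CO[Si](C)(C)C(C)(C)C
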